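**Retrosynthetic overview** (target positions: C1 = macrolactone C=O, C3–C6 = furanone carbons, C14 = tertiary carbinol, C15–C18 = diene, C19 = quaternary lactone carbon, C20 = CH2, C21 = acyloxy carbon, C22 = CHMe, C23 = δ-lactone C=O)
1. The furanone is closed last by gold-catalysed 5-endo attack of the C6 hydroxyl on a C3≡C4 ynone; the 22-membered ring is closed at C16–C17 (Stille); fragment A (C17–C23 plus C1–C4 as an iodoalkyne ester) and fragment B (C5–C16 aldehyde) are joined at C4–C5 by chromium-mediated alkynylation.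
2. Enabling feature: in the δ-lactone ring (O, C23, C22, C21, C20, C19) the O–C(=O) unit bridges quaternary C19 and C22, so this ring is a 2-pyrone [4+2] adduct minus its etheno bridge. An enantioselective inverse-demand Diels–Alder reaction of a 3-benzyloxycarbonyl-6-(benzyloxymethyl)-2-pyrone with a silyl vinyl ether makes C19–C20 and C21–C22 and sets C19 and C21.
3. Ozonolysis cleaves the temporary C=C bridge: one bridge carbon becomes the C19 ethyl group, the other is lost as formate; the activating ester is exchanged for the C22 methyl (alkylation, then decarboxylative protonation).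
4. Fragment B: C14 from (S)-linalool, C10/C11 by lactate-ketone anti-aldol, C6 from (R)-glyceraldehyde acetonide, C7/C8 by substrate-controlled anti-aldol, C9 by 1,3-anti reduction.
5. Ring order: bicyclo[2.2.2] lactone (key step) → monocyclic δ-lactone (bridge cleavage) → macrocycle (Stille) → furanone.

Key step: step 3

Assumption: the (S,S)-configured bis(oxazoline) ligand is taken to shield the pyrone face that leads to (1S,4S,8S)-6; if the sense proves opposite, the (R,R)-ligand is used unchanged otherwise.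

Step 1
Reactants: 1 2-(benzyloxy)-N-methoxy-N-methylacetamide
Product: 2 1-(benzyloxy)but-3-yn-2-one
Conditions: HC≡CMgBr (1.3 equiv), THF, −20 → 0 °C; aq. NH4Cl
Reagents that add atoms: ethynylmagnesium bromide, C#C[Mg]Br
Why: Weinreb ketone synthesis; the chelated tetrahedral adduct survives until work-up, so the ynone should form without over-addition.

Step 2
Reactants: 2 1-(benzyloxy)but-3-yn-2-one; 3 dibenzyl malonate
Product: 4 benzyl 6-[(benzyloxy)methyl]-2-oxo-2H-pyran-3-carboxylate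
Conditions: t-BuOK (0.1 equiv), THF, 0 °C → rt; then TsOH (cat.), toluene, 90 °C
Reagents that add atoms: none
Why: Michael addition of the malonate to the ynone and lactonisation of the dienol onto one ester is the classical synthesis of 6-substituted 3-alkoxycarbonyl-2-pyrones.

Step 3
Reactants: 4 benzyl 6-[(benzyloxy)methyl]-2-oxo-2H-pyran-3-carboxylate; 5 tert-butyldimethyl(vinyloxy)silane
Product: 6 benzyl (1S,4S,8S)-1-[(benzyloxy)methyl]-8-[(tert-butyldimethylsilyl)oxy]-3-oxo-2-oxabicyclo[2.2.2]oct-5-ene-4-carboxylate (endo: siloxy group syn to the C5=C6 bridge)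
Conditions: Cu(OTf)2 (10 mol%), (S,S)-2,2′-isopropylidenebis(4-tert-butyl-2-oxazoline) (11 mol%), 4 Å MS, CH2Cl2, −40 → −20 °C, 5 (3 equiv)
Reagents that add atoms: none
Why: Two-point binding of the pyrone 1,3-dicarbonyl (lactone C=O and benzyl ester) to the chiral divalent copper complex lowers its LUMO, and the silyl enol ether adds in an asynchronous inverse-electron-demand [4+2] cycloaddition (its CH2 attacks pyrone C6, the oxocarbenium then closes onto C3), forming C19–C20 and C21–C22 in one operation. The closest precedent is the chiral Lewis acid-catalysed inverse-demand Diels–Alder reaction of 3-alkoxycarbonyl-2-pyrones with vinyl ethers and silyl enol ethers, which gives isolable 2-oxabicyclo[2.2.2]octenones. Both rings close in the cycloaddition mode: the carbocycle through the two new C–C bonds, and the six-membered lactone ring (O2, C3, C4, C8, C7, C1) through the same two bonds across the existing O–C(=O) bridge. C1 (later C19) and C8 (later C21) should be set by the ligand-controlled face of the chelated pyrone together with endo approach of the siloxy group; C4 is fixed by the bridge and is reset later. The required regioselectivity (siloxy carbon bonded to the ester-bearing carbon) follows from the polarisation of the chelated pyrone (C6 electrophilic, C3 nucleophilic), and the low temperature should prevent loss of CO2 from the adduct.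

Step 4
Reactants: 6 benzyl (1S,4S,8S)-1-[(benzyloxy)methyl]-8-[(tert-butyldimethylsilyl)oxy]-3-oxo-2-oxabicyclo[2.2.2]oct-5-ene-4-carboxylate
Product: 8 benzyl (4S,6R)-6-[(benzyloxy)methyl]-4-[(tert-butyldimethylsilyl)oxy]-6-formyl-2-oxooxane-3-carboxylate (C3 epimers), via dialdehyde 7 (not isolated)
Conditions: O3, CH2Cl2/MeOH (5:1), −78 °C; Me2S, −78 °C → rt; then Et3N (0.1 equiv), rt
Reagents that add atoms: ozone, [O-][O+]=O
Why: Ozonolysis cleaves the only C=C (the temporary bridge); the formyl group on the carbon carrying two acyl groups is then lost to methanol by retro-Claisen deformylation, leaving the C19 aldehyde cis to the siloxy group.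

Step 5
Reactants: 8 benzyl (4S,6R)-6-[(benzyloxy)methyl]-4-[(tert-butyldimethylsilyl)oxy]-6-formyl-2-oxooxane-3-carboxylate
Product: 9 benzyl (4S,6S)-6-[(benzyloxy)methyl]-4-[(tert-butyldimethylsilyl)oxy]-6-ethenyl-2-oxooxane-3-carboxylate (C3 epimers)
Conditions: Zn, CH2I2, TiCl4, THF, 0 °C; then 8, CH2Cl2, 0 °C → rt
Reagents that add atoms: diiodomethane, ICI
Why: Takai–Lombardo methylenation is non-basic and aldehyde-selective, so the acidic malonate-type C–H, the lactone and the ester should be untouched.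

Step 6
Reactants: 9 benzyl (4S,6S)-6-[(benzyloxy)methyl]-4-[(tert-butyldimethylsilyl)oxy]-6-ethenyl-2-oxooxane-3-carboxylate
Product: 10 benzyl (4S,6S)-6-[(benzyloxy)methyl]-4-[(tert-butyldimethylsilyl)oxy]-6-ethenyl-3-methyl-2-oxooxane-3-carboxylate (C3 epimers)
Conditions: MeI, K2CO3, acetone, rt
Reagents that add atoms: iodomethane, CI
Why: C-methylation of the malonate-type enolate installs the C22 methyl; the configuration of this quaternary centre is immaterial because it is reset in step 7.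

Step 7
Reactants: 10 benzyl (4S,6S)-6-[(benzyloxy)methyl]-4-[(tert-butyldimethylsilyl)oxy]-6-ethenyl-3-methyl-2-oxooxane-3-carboxylate
Product: 12 (3S,4S,6R)-6-[(benzyloxy)methyl]-4-[(tert-butyldimethylsilyl)oxy]-6-ethyl-3-methyloxan-2-one, via malonic acid 11 (not isolated)
Conditions: H2 (1 atm), Pd/C, pyridine (0.5 equiv), EtOAc, rt; filter; toluene, 100 °C
Reagents that add atoms: none
Why: Pyridine-poisoned Pd/C should saturate the vinyl group (C19 ethyl) and cleave the benzyl ester while sparing the benzyl ether; thermal decarboxylation gives an enol that should be protonated on the face away from the adjacent siloxy group, placing the C22 methyl cis to it.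

Step 8
Reactants: 12 (3S,4S,6R)-6-[(benzyloxy)methyl]-4-[(tert-butyldimethylsilyl)oxy]-6-ethyl-3-methyloxan-2-one
Product: 13 (3S,4S,6R)-4-[(tert-butyldimethylsilyl)oxy]-6-ethyl-6-(hydroxymethyl)-3-methyloxan-2-one
Conditions: H2 (1 atm), Pd(OH)2/C, EtOAc, rt
Reagents that add atoms: none
Why: Hydrogenolysis of the benzyl ether; the alcohol is oxidised at once so that acyl migration to the primary hydroxyl has no time to occur.

Step 9
Reactants: 13 (3S,4S,6R)-4-[(tert-butyldimethylsilyl)oxy]-6-ethyl-6-(hydroxymethyl)-3-methyloxan-2-one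
Product: 14 (2R,4S,5S)-4-[(tert-butyldimethylsilyl)oxy]-2-ethyl-5-methyl-6-oxooxane-2-carbaldehyde
Conditions: Dess–Martin periodinane, NaHCO3, CH2Cl2, 0 °C → rt
Reagents that add atoms: none
Why: Neutral oxidation to a non-enolisable aldehyde; the epimerisable C22 centre is not exposed to base.

Step 10
Reactants: 15 dibromomethane; 16 tributyltin chloride
Product: 18 tributyl(dibromomethyl)stannane, via dibromomethyllithium 17 (not isolated)
Conditions: LDA, THF/Et2O, −95 °C; then Bu3SnCl, −95 → −60 °C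
Reagents that add atoms: none
Why: Deprotonation of dibromomethane and stannylation of the carbenoid at low temperature is the standard preparation of this olefination reagent.

Step 11
Reactants: 14 (2R,4S,5S)-4-[(tert-butyldimethylsilyl)oxy]-2-ethyl-5-methyl-6-oxooxane-2-carbaldehyde; 18 tributyl(dibromomethyl)stannane
Product: 19 (3S,4S,6R)-4-[(tert-butyldimethylsilyl)oxy]-6-ethyl-3-methyl-6-[(E)-2-(tributylstannyl)ethenyl]oxan-2-one
Conditions: CrCl2 (8 equiv), LiI (4 equiv), THF/DMF, rt, dark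
Reagents that add atoms: none
Why: Hodgson–Takai stannyl-olefination through a geminal dichromium species should give the (E)-alkenylstannane under neutral conditions that spare the β-siloxy lactone.

Step 12
Reactants: 19 (3S,4S,6R)-4-[(tert-butyldimethylsilyl)oxy]-6-ethyl-3-methyl-6-[(E)-2-(tributylstannyl)ethenyl]oxan-2-one
Product: 20 (3S,4S,6R)-6-ethyl-4-hydroxy-3-methyl-6-[(E)-2-(tributylstannyl)ethenyl]oxan-2-one
Conditions: HF·pyridine, pyridine, THF, 0 °C → rt
Reagents that add atoms: none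
Why: Pyridine-buffered HF should cleave the secondary silyl ether without protodestannylation or β-elimination.

Step 13
Reactants: 21 but-3-ynoic acid
Product: 22 4-iodobut-3-ynoic acid
Conditions: N-iodosuccinimide, AgNO3 (10 mol%), acetone, rt
Reagents that add atoms: N-iodosuccinimide, O=C1CCC(=O)N1I
Why: Silver-catalysed electrophilic iodination of a terminal alkyne through the silver acetylide.

Step 14
Reactants: 20 (3S,4S,6R)-6-ethyl-4-hydroxy-3-methyl-6-[(E)-2-(tributylstannyl)ethenyl]oxan-2-one; 22 4-iodobut-3-ynoic acid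
Product: 23 (2R,4S,5S)-2-ethyl-5-methyl-6-oxo-2-[(E)-2-(tributylstannyl)ethenyl]oxan-4-yl 4-iodobut-3-ynoate (fragment A)
Conditions: DIC, DMAP (5 mol%), CH2Cl2, −20 → 0 °C
Reagents that add atoms: none
Why: Carbodiimide esterification acylates C21–OH with retention; low temperature and only catalytic DMAP should limit alkyne-to-allene isomerisation and β-elimination.

Step 15
Reactants: 24 ethyl (S)-lactate
Product: 25 (S)-2-hydroxy-N-methoxy-N-methylpropanamide
Conditions: MeNH(OMe)·HCl, i-PrMgCl, THF, −20 → 0 °C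
Reagents that add atoms: N,O-dimethylhydroxylamine hydrochloride, CNOC.Cl
Why: Magnesium amide aminolysis of the ester gives the Weinreb amide without touching the stereocentre.

Step 16
Reactants: 25 (S)-2-hydroxy-N-methoxy-N-methylpropanamide
Product: 26 (S)-2-hydroxypentan-3-one
Conditions: EtMgBr (3 equiv), THF, 0 °C
Reagents that add atoms: ethylmagnesium bromide, CC[Mg]Br
Why: Weinreb ketone synthesis; the chelated adduct prevents over-addition.

Step 17
Reactants: 26 (S)-2-hydroxypentan-3-one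
Product: 27 (S)-3-oxopentan-2-yl benzoate
Conditions: Bz2O, DMAP, i-Pr2NEt, CH2Cl2, 0 °C → rt
Reagents that add atoms: benzoic anhydride, O=C(OC(=O)c1ccccc1)c1ccccc1
Why: Acylation of the secondary alcohol gives the lactate-derived ethyl ketone used for anti-aldol reactions.

Step 18
Reactants: 28 (S)-(+)-linalool [(3S)-3,7-dimethylocta-1,6-dien-3-ol]
Product: 29 triethyl{[(3S)-3,7-dimethylocta-1,6-dien-3-yl]oxy}silane
Conditions: TESOTf, 2,6-lutidine, CH2Cl2, −78 → 0 °C
Reagents that add atoms: triethylsilyl triflate, CC[Si](CC)(CC)OS(=O)(=O)C(F)(F)F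
Why: The silyl triflate silylates the tertiary alcohol; the purchased stereocentre becomes C14.

Step 19
Reactants: 29 triethyl{[(3S)-3,7-dimethylocta-1,6-dien-3-yl]oxy}silane
Product: 30 {[(3S)-5-(3,3-dimethyloxiran-2-yl)-3-methylpent-1-en-3-yl]oxy}triethylsilane (epoxide epimers)
Conditions: mCPBA, NaHCO3, CH2Cl2, 0 °C
Reagents that add atoms: 3-chloroperbenzoic acid, OOC(=O)c1cccc(Cl)c1
Why: The electron-rich trisubstituted alkene is epoxidised far faster than the hindered vinyl group; the epoxide masks the future C11 aldehyde.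

Step 20
Reactants: 30 {[(3S)-5-(3,3-dimethyloxiran-2-yl)-3-methylpent-1-en-3-yl]oxy}triethylsilane
Product: 31 (2S)-4-(3,3-dimethyloxiran-2-yl)-2-methyl-2-[(triethylsilyl)oxy]butanal
Conditions: O3, CH2Cl2, −78 °C; PPh3, −78 °C → rt
Reagents that add atoms: ozone, [O-][O+]=O
Why: Ozonolysis of the remaining vinyl group gives a non-enolisable α-siloxy aldehyde.

Step 21
Reactants: 31 (2S)-4-(3,3-dimethyloxiran-2-yl)-2-methyl-2-[(triethylsilyl)oxy]butanal
Product: 32 {[(3S)-5-(3,3-dimethyloxiran-2-yl)-3-methylpent-1-yn-3-yl]oxy}triethylsilane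
Conditions: dimethyl (1-diazo-2-oxopropyl)phosphonate, K2CO3, MeOH, 0 °C → rt
Reagents that add atoms: dimethyl (1-diazo-2-oxopropyl)phosphonate, COP(=O)(OC)C(=[N+]=[N-])C(C)=O
Why: Seyferth–Gilbert homologation (Ohira–Bestmann variant) converts the aldehyde into the terminal alkyne; there is no α-hydrogen to epimerise.

Step 22
Reactants: 32 {[(3S)-5-(3,3-dimethyloxiran-2-yl)-3-methylpent-1-yn-3-yl]oxy}triethylsilane
Product: 34 {[(4S)-6-(3,3-dimethyloxiran-2-yl)-4-methylhex-2-yn-4-yl]oxy}triethylsilane, via lithium acetylide 33 (not isolated)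
Conditions: n-BuLi, THF, −78 °C; MeI, −78 → 0 °C
Reagents that add atoms: iodomethane, CI
Why: Acetylide alkylation supplies the C16 methyl; the trisubstituted epoxide should tolerate the acetylide at low temperature.

Step 23
Reactants: 34 {[(4S)-6-(3,3-dimethyloxiran-2-yl)-4-methylhex-2-yn-4-yl]oxy}triethylsilane
Product: 35 (4S)-4-methyl-4-[(triethylsilyl)oxy]hept-5-ynal
Conditions: H5IO6, Et2O, 0 °C
Reagents that add atoms: none
Why: Periodic acid opens the epoxide and cleaves the resulting glycol in one pot, releasing acetone and the C11 aldehyde.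

Step 24
Reactants: 27 (S)-3-oxopentan-2-yl benzoate; 35 (4S)-4-methyl-4-[(triethylsilyl)oxy]hept-5-ynal
Product: 37 (2S,4R,5R,8S)-5-hydroxy-4,8-dimethyl-3-oxo-8-[(triethylsilyl)oxy]undec-9-yn-2-yl benzoate, via boron enolate 36 (not isolated)
Conditions: (c-Hex)2BCl, Me2NEt, Et2O, −78 → 0 °C; 35, −78 → −20 °C; MeOH, pH 7 buffer, H2O2, 0 °C
Reagents that add atoms: none
Why: Paterson anti-aldol: the (E)-enol borinate reacts through a chair transition state in which the benzoyloxy stereocentre directs the aldehyde face, which should set C10 and C11 (anti) as in the target.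

Step 25
Reactants: 37 (2S,4R,5R,8S)-5-hydroxy-4,8-dimethyl-3-oxo-8-[(triethylsilyl)oxy]undec-9-yn-2-yl benzoate
Product: 38 (2S,4R,5R,8S)-5-methoxy-4,8-dimethyl-3-oxo-8-[(triethylsilyl)oxy]undec-9-yn-2-yl benzoate
Conditions: Me3OBF4, 1,8-bis(dimethylamino)naphthalene, CH2Cl2, 0 °C → rt
Reagents that add atoms: trimethyloxonium tetrafluoroborate, C[O+](C)C.F[B-](F)(F)F
Why: Meerwein methylation under non-basic conditions forms the C11 methyl ether without retro-aldol or epimerisation.

Step 26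
Reactants: 38 (2S,4R,5R,8S)-5-methoxy-4,8-dimethyl-3-oxo-8-[(triethylsilyl)oxy]undec-9-yn-2-yl benzoate
Product: 39 (4R,5R,8S)-5-methoxy-4,8-dimethyl-8-[(triethylsilyl)oxy]undec-9-yn-3-one
Conditions: SmI2 (2.5 equiv), THF/MeOH, 0 °C
Reagents that add atoms: none
Why: Divalent samarium reductively cleaves the α-benzoyloxy C–O bond, turning the auxiliary into the ethyl group that carries C8 and its methyl.

Step 27
Reactants: 39 (4R,5R,8S)-5-methoxy-4,8-dimethyl-8-[(triethylsilyl)oxy]undec-9-yn-3-one; 40 (R)-2,3-O-isopropylideneglyceraldehyde [(4R)-2,2-dimethyl-1,3-dioxolane-4-carbaldehyde, freshly distilled]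
Product: 42 C5–C16 anti-aldol adduct 1-[(4R)-2,2-dimethyl-1,3-dioxolan-4-yl]-1-hydroxy-5-methoxy-2,4,8-trimethyl-8-[(triethylsilyl)oxy]undec-9-yn-3-one (C6–C8/C10/C11/C14 as in the target), via boron enolate 41 (not isolated)
Conditions: (c-Hex)2BCl, Et3N, Et2O, 0 °C; 40, −78 → −20 °C; MeOH, pH 7 buffer, H2O2, 0 °C
Reagents that add atoms: none
Why: Substrate-controlled Paterson anti-aldol: the (E)-enol borinate forms on the ethyl side, the C10 stereocentre should direct the 8,10-anti relationship, and Felkin (polar) addition to the α-alkoxy aldehyde gives the 6,7-anti diol pattern, so both partners are matched for C7 and C8.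

Step 28
Reactants: 42 C5–C16 anti-aldol adduct (C9 ketone)
Product: 43 C5–C16 segment with C7/C9 anti-diol (C5/C6 acetonide; C11 OMe; C14 OTES; C15≡C16)
Conditions: Me4NBH(OAc)3, MeCN/AcOH (1:1), −30 °C
Reagents that add atoms: none
Why: Evans–Saksena reduction: hydride is delivered intramolecularly from the C7 alkoxyborohydride through a chair, which should give the 1,3-anti diol and thus C9.

Step 29
Reactants: 43 C7/C9 anti-diol
Product: 44 C7/C9 bis(tert-butyldimethylsilyl) ether
Conditions: TBSOTf (2.5 equiv), 2,6-lutidine, CH2Cl2, −78 → 0 °C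
Reagents that add atoms: tert-butyldimethylsilyl triflate, CC(C)(C)[Si](C)(C)OS(=O)(=O)C(F)(F)F
Why: The silyl triflate protects both hindered secondary alcohols.

Step 30
Reactants: 44 C7/C9 bis(tert-butyldimethylsilyl) ether
Product: 45 C5/C6/C14 triol (C7/C9 OTBS; C15≡C16)
Conditions: CSA (0.2 equiv), MeOH, 0 °C → rt
Reagents that add atoms: none
Why: Acid methanolysis removes the terminal acetonide and the triethylsilyl ether while the hindered secondary TBS ethers should survive; done at the alkyne stage there is no ionisable allylic carbinol, and any C14 silyl ether that survives converges in step 31.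

Step 31
Reactants: 45 C5/C6/C14 triol
Product: 46 C5/C6/C14 tris(triethylsilyl) ether
Conditions: TESOTf (4 equiv), 2,6-lutidine, CH2Cl2, −78 → 0 °C
Reagents that add atoms: triethylsilyl triflate, CC[Si](CC)(CC)OS(=O)(=O)C(F)(F)F
Why: Exhaustive silylation gives a labile ether at C6 (to be removed before the TBS ethers) and a primary ether at C5 that can be oxidised directly.

Step 32
Reactants: 46 C5/C6/C14 tris(triethylsilyl) ether
Product: 48 (E)-C16 vinyl iodide (C5–C16 segment), via alkenylzirconocene 47 (not isolated)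
Conditions: Cp2Zr(H)Cl (2.5 equiv), THF, rt → 40 °C; I2, 0 °C
Reagents that add atoms: iodine, II
Why: syn-Hydrozirconation places zirconium on the less hindered alkyne carbon (C16, remote from quaternary C14) and iodinolysis proceeds with retention, which should give the (E)-trisubstituted iodide.

Step 33
Reactants: 48 (E)-C16 vinyl iodide
Product: 49 C5 aldehyde (fragment B: C6 OTES; C7/C9 OTBS; C11 OMe; C14 OTES; C16 iodide)
Conditions: (COCl)2, DMSO, CH2Cl2, −78 °C; Et3N, −78 → −30 °C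
Reagents that add atoms: none
Why: Swern conditions convert primary triethylsilyl ethers directly into aldehydes while secondary and tertiary silyl ethers stay; the cold quench should avoid C6 epimerisation.

Step 34
Reactants: 23 fragment A; 49 fragment B
Product: 50 C5 carbinol coupling product (C4≡C3 alkyne; C5 epimers; alkenyl iodide and alkenylstannane intact)
Conditions: CrCl2 (nickel-free, 6 equiv), THF, rt
Reagents that add atoms: none
Why: Takai-type alkynylation: divalent chromium inserts into the alkynyl C–I bond without nickel, so the alkenyl iodide is left alone and the alkynylchromium adds to the aldehyde under neutral conditions; both C5 epimers are usable.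

Step 35
Reactants: 50 C5 carbinol coupling product
Product: 51 22-membered macrocyclic propargylic alcohol (15E,17E-diene)
Conditions: Pd2(dba)3·CHCl3 (15 mol%), AsPh3 (0.6 equiv), DMF/THF (1 mM), 40 °C
Reagents that add atoms: none
Why: Stille macrocyclisation between the (E)-alkenylstannane and the (E)-alkenyl iodide is stereoretentive and neutral, and high dilution should favour ring closure.

Step 36
Reactants: 51 macrocyclic propargylic alcohol
Product: 52 macrocyclic C5 ynone
Conditions: Dess–Martin periodinane, NaHCO3, CH2Cl2, 0 °C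
Reagents that add atoms: none
Why: Buffered oxidation of the propargylic alcohol converges both C5 epimers to the ynone.

Step 37
Reactants: 52 macrocyclic C5 ynone
Product: 53 C6-hydroxy ynone (C7/C9 OTBS and C14 OTES retained)
Conditions: HF·pyridine, pyridine, THF, 0 °C
Reagents that add atoms: none
Why: The secondary triethylsilyl ether next to the ketone should be cleaved much faster than the TBS ethers and the tertiary silyl ether, freeing only the C6 hydroxyl.

Step 38
Reactants: 53 C6-hydroxy ynone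
Product: 54 silyl-protected furanone macrolide
Conditions: (Ph3P)AuNTf2 (5 mol%), toluene, rt
Reagents that add atoms: none
Why: Cationic monovalent gold activates the ynone for 5-endo-dig attack of the C6 hydroxyl at C3 (known cyclisation of γ-hydroxyalkynones to 3(2H)-furanones); C7–OH is still protected, so a pyranone cannot form, and the neutral conditions should not epimerise C6.

Step 39
Reactants: 54 silyl-protected furanone macrolide
Product: 55 CNP0226414.1
Conditions: HF·pyridine (excess), pyridine, THF, 0 °C → rt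
Reagents that add atoms: none
Why: Buffered HF removes the two TBS ethers and the tertiary triethylsilyl ether without base, which protects C6, C22 and the β-acyloxy lactone.

**Compound list**
1 | 2-(benzyloxy)-N-methoxy-N-methylacetamide | CON(C)C(=O)COCc1ccccc1 | starting material
2 | 1-(benzyloxy)but-3-yn-2-one | C#CC(=O)COCc1ccccc1 | intermediate
3 | dibenzyl malonate | O=C(CC(=O)OCc1ccccc1)OCc1ccccc1 | starting material
4 | benzyl 6-[(benzyloxy)methyl]-2-oxo-2H-pyran-3-carboxylate | O=C1OC(COCc2ccccc2)=CC=C1C(=O)OCc1ccccc1 | intermediate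
5 | tert-butyldimethyl(vinyloxy)silane | C=CO[Si](C)(C)C(C)(C)C | starting material
6 | benzyl (1S,4S,8S)-1-[(benzyloxy)methyl]-8-[(tert-butyldimethylsilyl)oxy]-3-oxo-2-oxabicyclo[2.2.2]oct-5-ene-4-carboxylate | O=C1O[C@@]2(COCc3ccccc3)C[C@H](O[Si](C)(C)C(C)(C)C)[C@]1(C(=O)OCc1ccccc1)C=C2 | intermediate
7 | benzyl (3R,4S,6R)-6-[(benzyloxy)methyl]-4-[(tert-butyldimethylsilyl)oxy]-3,6-diformyl-2-oxooxane-3-carboxylate | O=C[C@]1(COCc2ccccc2)C[C@H](O[Si](C)(C)C(C)(C)C)[C@@](C=O)(C(=O)OCc2ccccc2)C(=O)O1 | intermediate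
8 | benzyl (4S,6R)-6-[(benzyloxy)methyl]-4-[(tert-butyldimethylsilyl)oxy]-6-formyl-2-oxooxane-3-carboxylate (C3 epimers) | O=C[C@]1(COCc2ccccc2)C[C@H](O[Si](C)(C)C(C)(C)C)C(C(=O)OCc2ccccc2)C(=O)O1 | intermediate
9 | benzyl (4S,6S)-6-[(benzyloxy)methyl]-4-[(tert-butyldimethylsilyl)oxy]-6-ethenyl-2-oxooxane-3-carboxylate (C3 epimers) | C=C[C@]1(COCc2ccccc2)C[C@H](O[Si](C)(C)C(C)(C)C)C(C(=O)OCc2ccccc2)C(=O)O1 | intermediate
10 | benzyl (4S,6S)-6-[(benzyloxy)methyl]-4-[(tert-butyldimethylsilyl)oxy]-6-ethenyl-3-methyl-2-oxooxane-3-carboxylate (C3 epimers) | C=C[C@]1(COCc2ccccc2)C[C@H](O[Si](C)(C)C(C)(C)C)C(C)(C(=O)OCc2ccccc2)C(=O)O1 | intermediate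
11 | (4S,6R)-6-[(benzyloxy)methyl]-4-[(tert-butyldimethylsilyl)oxy]-6-ethyl-3-methyl-2-oxooxane-3-carboxylic acid (C3 epimers) | CC[C@]1(COCc2ccccc2)C[C@H](O[Si](C)(C)C(C)(C)C)C(C)(C(=O)O)C(=O)O1 | intermediate
12 | (3S,4S,6R)-6-[(benzyloxy)methyl]-4-[(tert-butyldimethylsilyl)oxy]-6-ethyl-3-methyloxan-2-one | CC[C@]1(COCc2ccccc2)C[C@H](O[Si](C)(C)C(C)(C)C)[C@H](C)C(=O)O1 | intermediate
13 | (3S,4S,6R)-4-[(tert-butyldimethylsilyl)oxy]-6-ethyl-6-(hydroxymethyl)-3-methyloxan-2-one | CC[C@]1(CO)C[C@H](O[Si](C)(C)C(C)(C)C)[C@H](C)C(=O)O1 | intermediate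
14 | (2R,4S,5S)-4-[(tert-butyldimethylsilyl)oxy]-2-ethyl-5-methyl-6-oxooxane-2-carbaldehyde | CC[C@]1(C=O)C[C@H](O[Si](C)(C)C(C)(C)C)[C@H](C)C(=O)O1 | intermediate
15 | dibromomethane | BrCBr | starting material
16 | tributyltin chloride | CCCC[Sn](Cl)(CCCC)CCCC | starting material
17 | dibromomethyllithium | [Li]C(Br)Br | intermediate
18 | tributyl(dibromomethyl)stannane | CCCC[Sn](CCCC)(CCCC)C(Br)Br | intermediate
19 | (3S,4S,6R)-4-[(tert-butyldimethylsilyl)oxy]-6-ethyl-3-methyl-6-[(E)-2-(tributylstannyl)ethenyl]oxan-2-one | CC[C@]1(/C=C/[Sn](CCCC)(CCCC)CCCC)C[C@H](O[Si](C)(C)C(C)(C)C)[C@H](C)C(=O)O1 | intermediate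
20 | (3S,4S,6R)-6-ethyl-4-hydroxy-3-methyl-6-[(E)-2-(tributylstannyl)ethenyl]oxan-2-one | CC[C@]1(/C=C/[Sn](CCCC)(CCCC)CCCC)C[C@H](O)[C@H](C)C(=O)O1 | intermediate
21 | but-3-ynoic acid | C#CCC(=O)O | starting material
22 | 4-iodobut-3-ynoic acid | OC(=O)CC#CI | intermediate
23 | (2R,4S,5S)-2-ethyl-5-methyl-6-oxo-2-[(E)-2-(tributylstannyl)ethenyl]oxan-4-yl 4-iodobut-3-ynoate (fragment A) | CC[C@]1(/C=C/[Sn](CCCC)(CCCC)CCCC)C[C@H](OC(=O)CC#CI)[C@H](C)C(=O)O1 | intermediate
24 | ethyl (S)-lactate | C[C@H](O)C(=O)OCC | starting material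
25 | (S)-2-hydroxy-N-methoxy-N-methylpropanamide | C[C@H](O)C(=O)N(C)OC | intermediate
26 | (S)-2-hydroxypentan-3-one | C[C@H](O)C(=O)CC | intermediate
27 | (S)-3-oxopentan-2-yl benzoate | C[C@H](OC(=O)c1ccccc1)C(=O)CC | intermediate
28 | (S)-(+)-linalool | C=C[C@@](C)(O)CCC=C(C)C | starting material
29 | triethyl{[(3S)-3,7-dimethylocta-1,6-dien-3-yl]oxy}silane | C=C[C@@](C)(O[Si](CC)(CC)CC)CCC=C(C)C | intermediate
30 | {[(3S)-5-(3,3-dimethyloxiran-2-yl)-3-methylpent-1-en-3-yl]oxy}triethylsilane (epoxide epimers) | C=C[C@@](C)(O[Si](CC)(CC)CC)CCC1OC1(C)C | intermediate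
31 | (2S)-4-(3,3-dimethyloxiran-2-yl)-2-methyl-2-[(triethylsilyl)oxy]butanal | O=C[C@@](C)(O[Si](CC)(CC)CC)CCC1OC1(C)C | intermediate
32 | {[(3S)-5-(3,3-dimethyloxiran-2-yl)-3-methylpent-1-yn-3-yl]oxy}triethylsilane | C#C[C@@](C)(O[Si](CC)(CC)CC)CCC1OC1(C)C | intermediate
33 | lithium acetylide of 32 | [Li]C#C[C@@](C)(O[Si](CC)(CC)CC)CCC1OC1(C)C | intermediate
34 | {[(4S)-6-(3,3-dimethyloxiran-2-yl)-4-methylhex-2-yn-4-yl]oxy}triethylsilane | CC#C[C@@](C)(O[Si](CC)(CC)CC)CCC1OC1(C)C | intermediate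
35 | (4S)-4-methyl-4-[(triethylsilyl)oxy]hept-5-ynal | CC#C[C@@](C)(O[Si](CC)(CC)CC)CCC=O | intermediate
36 | (E)-enol dicyclohexylborinate of 27 | C/C=C(/OB(C1CCCCC1)C1CCCCC1)[C@H](C)OC(=O)c1ccccc1 | intermediate
37 | (2S,4R,5R,8S)-5-hydroxy-4,8-dimethyl-3-oxo-8-[(triethylsilyl)oxy]undec-9-yn-2-yl benzoate | CC#C[C@@](C)(O[Si](CC)(CC)CC)CC[C@@H](O)[C@@H](C)C(=O)[C@H](C)OC(=O)c1ccccc1 | intermediate
38 | (2S,4R,5R,8S)-5-methoxy-4,8-dimethyl-3-oxo-8-[(triethylsilyl)oxy]undec-9-yn-2-yl benzoate | CC#C[C@@](C)(O[Si](CC)(CC)CC)CC[C@@H](OC)[C@@H](C)C(=O)[C@H](C)OC(=O)c1ccccc1 | intermediate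
39 | (4R,5R,8S)-5-methoxy-4,8-dimethyl-8-[(triethylsilyl)oxy]undec-9-yn-3-one | CC#C[C@@](C)(O[Si](CC)(CC)CC)CC[C@@H](OC)[C@@H](C)C(=O)CC | intermediate
40 | (R)-2,3-O-isopropylideneglyceraldehyde | O=C[C@H]1COC(C)(C)O1 | starting material
41 | (E)-enol dicyclohexylborinate of 39 | CC#C[C@@](C)(O[Si](CC)(CC)CC)CC[C@@H](OC)[C@@H](C)/C(OB(C1CCCCC1)C1CCCCC1)=C\C | intermediate
42 | C5–C16 anti-aldol adduct (C9 ketone; C7 OH; C5/C6 acetonide) | CC#C[C@@](C)(O[Si](CC)(CC)CC)CC[C@@H](OC)[C@@H](C)C(=O)[C@H](C)[C@H](O)[C@H]1COC(C)(C)O1 | intermediate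
43 | C5–C16 segment with C7/C9 anti-diol | CC#C[C@@](C)(O[Si](CC)(CC)CC)CC[C@@H](OC)[C@@H](C)[C@@H](O)[C@H](C)[C@H](O)[C@H]1COC(C)(C)O1 | intermediate
44 | C7/C9 bis(tert-butyldimethylsilyl) ether | CC#C[C@@](C)(O[Si](CC)(CC)CC)CC[C@@H](OC)[C@@H](C)[C@@H](O[Si](C)(C)C(C)(C)C)[C@H](C)[C@H](O[Si](C)(C)C(C)(C)C)[C@H]1COC(C)(C)O1 | intermediate
45 | C5/C6/C14 triol | CC#C[C@@](C)(O)CC[C@@H](OC)[C@@H](C)[C@@H](O[Si](C)(C)C(C)(C)C)[C@H](C)[C@H](O[Si](C)(C)C(C)(C)C)[C@H](O)CO | intermediate
46 | C5/C6/C14 tris(triethylsilyl) ether | CC#C[C@@](C)(O[Si](CC)(CC)CC)CC[C@@H](OC)[C@@H](C)[C@@H](O[Si](C)(C)C(C)(C)C)[C@H](C)[C@H](O[Si](C)(C)C(C)(C)C)[C@H](O[Si](CC)(CC)CC)CO[Si](CC)(CC)CC | intermediate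
47 | C16 alkenylzirconocene chloride | Cl[Zr](C1C=CC=C1)(C1C=CC=C1)/C(C)=C/[C@@](C)(O[Si](CC)(CC)CC)CC[C@@H](OC)[C@@H](C)[C@@H](O[Si](C)(C)C(C)(C)C)[C@H](C)[C@H](O[Si](C)(C)C(C)(C)C)[C@H](O[Si](CC)(CC)CC)CO[Si](CC)(CC)CC | intermediate
48 | (E)-C16 vinyl iodide (C5 OTES) | I/C(C)=C/[C@@](C)(O[Si](CC)(CC)CC)CC[C@@H](OC)[C@@H](C)[C@@H](O[Si](C)(C)C(C)(C)C)[C@H](C)[C@H](O[Si](C)(C)C(C)(C)C)[C@H](O[Si](CC)(CC)CC)CO[Si](CC)(CC)CC | intermediate
49 | C5 aldehyde (fragment B) | I/C(C)=C/[C@@](C)(O[Si](CC)(CC)CC)CC[C@@H](OC)[C@@H](C)[C@@H](O[Si](C)(C)C(C)(C)C)[C@H](C)[C@H](O[Si](C)(C)C(C)(C)C)[C@H](O[Si](CC)(CC)CC)C=O | intermediate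
50 | C5 carbinol coupling product (C5 epimers) | I/C(C)=C/[C@@](C)(O[Si](CC)(CC)CC)CC[C@@H](OC)[C@@H](C)[C@@H](O[Si](C)(C)C(C)(C)C)[C@H](C)[C@H](O[Si](C)(C)C(C)(C)C)[C@H](O[Si](CC)(CC)CC)C(O)C#CCC(=O)O[C@H]1C[C@](CC)(/C=C/[Sn](CCCC)(CCCC)CCCC)OC(=O)[C@H]1C | intermediate
51 | macrocyclic propargylic alcohol (C5 epimers) | CC[C@]12/C=C/C(C)=C/[C@@](C)(O[Si](CC)(CC)CC)CC[C@@H](OC)[C@@H](C)[C@@H](O[Si](C)(C)C(C)(C)C)[C@H](C)[C@H](O[Si](C)(C)C(C)(C)C)[C@H](O[Si](CC)(CC)CC)C(O)C#CCC(=O)O[C@@H](C1)[C@H](C)C(=O)O2 | intermediate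
52 | macrocyclic C5 ynone | CC[C@]12/C=C/C(C)=C/[C@@](C)(O[Si](CC)(CC)CC)CC[C@@H](OC)[C@@H](C)[C@@H](O[Si](C)(C)C(C)(C)C)[C@H](C)[C@H](O[Si](C)(C)C(C)(C)C)[C@H](O[Si](CC)(CC)CC)C(=O)C#CCC(=O)O[C@@H](C1)[C@H](C)C(=O)O2 | intermediate
53 | C6-hydroxy ynone | CC[C@]12/C=C/C(C)=C/[C@@](C)(O[Si](CC)(CC)CC)CC[C@@H](OC)[C@@H](C)[C@@H](O[Si](C)(C)C(C)(C)C)[C@H](C)[C@H](O[Si](C)(C)C(C)(C)C)[C@H](O)C(=O)C#CCC(=O)O[C@@H](C1)[C@H](C)C(=O)O2 | intermediate
54 | silyl-protected furanone macrolide | CC[C@]12/C=C/C(C)=C/[C@@](C)(O[Si](CC)(CC)CC)CC[C@@H](OC)[C@@H](C)[C@@H](O[Si](C)(C)C(C)(C)C)[C@H](C)[C@H](O[Si](C)(C)C(C)(C)C)[C@@H]3OC(=CC3=O)CC(=O)O[C@@H](C1)[C@H](C)C(=O)O2 | intermediate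
55 | CNP0226414.1 | CC[C@]12/C=C/C(C)=C/[C@@](C)(O)CC[C@@H](OC)[C@@H](C)[C@@H](O)[C@H](C)[C@H](O)[C@@H]3OC(=CC3=O)CC(=O)O[C@@H](C1)[C@H](C)C(=O)O2 | target

For 42–54 the locants are those of the target; every stereocentre has the spatial arrangement of the corresponding target carbon, as written in the SMILES.

**Count:** 39 steps in total; longest linear sequence 22 steps (28 → 55, steps 18–39).

**Steps most likely to fail**

Step 3. The cycloaddition may stall, or lose facial and endo selectivity, because the enol ether must attack a fully substituted pyrone C6 inside the chiral pocket. Fallback: setting out from 4 (with 5), the uncatalysed cycloaddition under high pressure (CH2Cl2, 12 kbar, rt) should give the racemic endo adduct, that is 6 together with its enantiomer benzyl (1R,4R,8R)-1-[(benzyloxy)methyl]-8-[(tert-butyldimethylsilyl)oxy]-3-oxo-2-oxabicyclo[2.2.2]oct-5-ene-4-carboxylate F1. Preparative chromatography on a chiral stationary phase separates the two, and the route is rejoined at 6.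

Step 34. The alkenyl iodide may be reduced or activated, or the 3-alkynoate may isomerise to the allenoate, before the alkynylchromium adds to the hindered α-siloxy aldehyde. Fallback (the two unions are exchanged): setting out from 20, esterification with but-3-ynoic acid 21 (DIC, DMAP cat.) gives (2R,4S,5S)-2-ethyl-5-methyl-6-oxo-2-[(E)-2-(tributylstannyl)ethenyl]oxan-4-yl but-3-ynoate F4. Stille coupling of F4 with 49 (Pd2(dba)3, AsPh3, DMF) gives the open-chain dienyl C5 aldehyde with terminal alkyne F5. AgNO3-catalysed iodination with N-iodosuccinimide gives the iodoalkyne aldehyde F6, and the same chromium-mediated alkynylation, now intramolecular at high dilution (CrCl2, THF), closes the ring and rejoins the route at 51; step 35 is then not needed.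

Step 7. Protonation of the enol left by decarboxylation may show poor facial selectivity and give the C22 epimer. Fallback: setting out from 9 (step 6 omitted), hydrogenation with Pd/C and pyridine gives (4S,6R)-6-[(benzyloxy)methyl]-4-[(tert-butyldimethylsilyl)oxy]-6-ethyl-2-oxooxane-3-carboxylic acid F2. Decarboxylative Mannich methylenation (aqueous CH2O, Et2NH, then NaOAc/AcOH, 80 °C) gives (4S,6R)-6-[(benzyloxy)methyl]-4-[(tert-butyldimethylsilyl)oxy]-6-ethyl-3-methylideneoxan-2-one F3. Hydrogenation over Rh/Al2O3 from the face opposite the siloxy group should then set C22, rejoining the route at 12.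

Further compounds
F1 | step 3 | benzyl (1R,4R,8R)-1-[(benzyloxy)methyl]-8-[(tert-butyldimethylsilyl)oxy]-3-oxo-2-oxabicyclo[2.2.2]oct-5-ene-4-carboxylate | O=C1O[C@]2(COCc3ccccc3)C[C@@H](O[Si](C)(C)C(C)(C)C)[C@@]1(C(=O)OCc1ccccc1)C=C2
F2 | step 7 | (4S,6R)-6-[(benzyloxy)methyl]-4-[(tert-butyldimethylsilyl)oxy]-6-ethyl-2-oxooxane-3-carboxylic acid | CC[C@]1(COCc2ccccc2)C[C@H](O[Si](C)(C)C(C)(C)C)C(C(=O)O)C(=O)O1
F3 | step 7 | (4S,6R)-6-[(benzyloxy)methyl]-4-[(tert-butyldimethylsilyl)oxy]-6-ethyl-3-methylideneoxan-2-one | CC[C@]1(COCc2ccccc2)C[C@H](O[Si](C)(C)C(C)(C)C)C(=C)C(=O)O1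
F4 | step 34 | (2R,4S,5S)-2-ethyl-5-methyl-6-oxo-2-[(E)-2-(tributylstannyl)ethenyl]oxan-4-yl but-3-ynoate | CC[C@]1(/C=C/[Sn](CCCC)(CCCC)CCCC)C[C@H](OC(=O)CC#C)[C@H](C)C(=O)O1
F5 | step 34 | open-chain dienyl C5 aldehyde with terminal alkyne ester | CC[C@]1(/C=C/C(C)=C/[C@@](C)(O[Si](CC)(CC)CC)CC[C@@H](OC)[C@@H](C)[C@@H](O[Si](C)(C)C(C)(C)C)[C@H](C)[C@H](O[Si](C)(C)C(C)(C)C)[C@H](O[Si](CC)(CC)CC)C=O)C[C@H](OC(=O)CC#C)[C@H](C)C(=O)O1
F6 | step 34 | open-chain dienyl C5 aldehyde with iodoalkyne ester | CC[C@]1(/C=C/C(C)=C/[C@@](C)(O[Si](CC)(CC)CC)CC[C@@H](OC)[C@@H](C)[C@@H](O[Si](C)(C)C(C)(C)C)[C@H](C)[C@H](O[Si](C)(C)C(C)(C)C)[C@H](O[Si](CC)(CC)CC)C=O)C[C@H](OC(=O)CC#CI)[C@H](C)C(=O)O1
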